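**Retrosynthetic overview** (abietane locants: ring B = C-5 to C-10, ring C = C-8, C-9, C-11 to C-14, acid chain = C-1 to C-3 on C-10)
1. Target 26 ⇐ 25 ⇐ 23: the C-3 acid and O-11 are carried as a temporary seven-membered aryl lactone that is opened last; O-14 is unmasked by chelation-controlled demethylation.
2. 23 ⇐ 20: the C-7 carbinol is oxidised and the C-6 allyl ester, an activating group, is excised by Pd-mediated decarboxylation.
3. 20 ⇐ 15 + 18: a photoenolisation/Diels–Alder reaction forms C-6–C-7 and C-5–C-10 (ring B) and sets C-5 and the quaternary C-10 from a racemic aldehyde.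
4. Enabling feature: the formyl carbon C-7 on C-8 is ortho to the benzylic C-10–H on C-9 of ring C, so light turns C-7=C-8–C-9=C-10 into a diene through the arene; the lactone ring (C-10, C-1, C-2, C-3, O, C-11, C-9) fixes the geometry at C-9=C-10.
5. 15 ⇐ 8 ⇐ 1. Ring order: ring C (bought), oxepinone ring (step 6), ring B (step 9), oxepinone opened (step 13).

Key step: step 9

**Remarks.** Allyl diethylphosphonoacetate 17 and (R,R)-TADDOL are taken as commercial. Compounds 11–15 are deliberately racemic at C-10, because that centre is planarised in step 9. The (R,R)-ligand is assigned to the (5S,10S) series by analogy only; the antipodal ligand gives the mirror image.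

**Step 1**
Reactants: 1 1,3-dimethoxybenzene; 2 acetone
Product: 4 2-(2,6-dimethoxyphenyl)propan-2-ol, via 2,6-dimethoxyphenyllithium 3 (not isolated)
Conditions: n-BuLi, THF, 0 °C to rt; then 2, −78 °C to rt; H2O
Reagents that add atoms: none
Why: Directed ortho-metalation at the position between the two methoxy groups, then 1,2-addition of the aryllithium to acetone.

**Step 2**
Reactants: 4 2-(2,6-dimethoxyphenyl)propan-2-ol
Product: 5 1,3-dimethoxy-2-(propan-2-yl)benzene
Conditions: Et3SiH, TFA, CH2Cl2, 0 °C to rt
Reagents that add atoms: none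
Why: Ionic hydrogenation; the tertiary benzylic cation from the electron-rich arene is reduced by silane hydride.

**Step 3**
Reactants: 5 1,3-dimethoxy-2-(propan-2-yl)benzene
Product: 8 2,4-dimethoxy-3-(propan-2-yl)phenol, via aryllithium 6 (not isolated), via arylboronate 7 (not isolated)
Conditions: s-BuLi, TMEDA, Et2O, 0 °C; B(OMe)3, −78 °C to rt; then 30% H2O2, aq NaOH, 0 °C
Reagents that add atoms: hydrogen peroxide, OO
Why: Methoxy-directed ortho-lithiation (the two ortho sites are equivalent), borylation and oxidative 1,2-aryl shift from boron to oxygen should give the phenol that becomes O-11.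

**Step 4**
Reactants: 8 2,4-dimethoxy-3-(propan-2-yl)phenol; 9 (E)-1-bromobut-2-ene
Product: 10 1-[(2E)-but-2-en-1-yloxy]-2,4-dimethoxy-3-(propan-2-yl)benzene
Conditions: K2CO3, acetone, reflux
Reagents that add atoms: none
Why: Williamson O-alkylation of the phenoxide at the primary allylic carbon.

**Step 5**
Reactants: 10 crotyl aryl ether
Product: 12 rac-6-(but-3-en-2-yl)-2,4-dimethoxy-3-(propan-2-yl)phenol, via ortho-dienone 11 (not isolated)
Conditions: PhNEt2, 190 °C
Reagents that add atoms: none
Why: Aromatic Claisen rearrangement to the only free ortho position (future C-9) installs the C-10 methine with its methyl group; the new stereocentre is racemic and is erased later.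

**Step 6**
Reactants: 12 rac-6-(but-3-en-2-yl)-2,4-dimethoxy-3-(propan-2-yl)phenol
Product: 13 rac-7,9-dimethoxy-5-methyl-8-(propan-2-yl)-4,5-dihydro-1-benzoxepin-2(3H)-one
Conditions: Pd(OAc)2 (cat.), dppb (cat.), CO/H2 (1:1, 40 bar), PhMe, 110 °C
Reagents that add atoms: carbon monoxide, [C-]#[O+]
Why: Pd-catalysed cyclocarbonylation of a 2-allylphenol; anti-Markovnikov hydropalladation (favoured by the allylic branch and the wide-bite diphosphine), CO insertion and phenol capture should close the seven-membered lactone.

**Step 7**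
Reactants: 13 lactone
Product: 15 rac-7,9-dimethoxy-5-methyl-2-oxo-8-(propan-2-yl)-2,3,4,5-tetrahydro-1-benzoxepine-6-carbaldehyde, via chloro(methoxy)methyl arene 14 (not isolated)
Conditions: Cl2CHOMe, TiCl4, CH2Cl2, −78 to 0 °C; then H2O
Reagents that add atoms: dichloromethyl methyl ether, COC(Cl)Cl; water, O
Why: Rieche formylation at the single remaining aromatic C–H (future C-8), which is para and ortho to methoxy groups.

**Step 8**
Reactants: 16 methacrolein; 17 allyl diethylphosphonoacetate
Product: 18 prop-2-en-1-yl (2E)-4-methylpenta-2,4-dienoate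
Conditions: LiCl, DBU, MeCN, 0 °C to rt
Reagents that add atoms: none
Why: Horner–Wadsworth–Emmons olefination under Masamune–Roush conditions should give the E-enoate.

**Step 9**
Reactants: 15 aldehyde lactone; 18 allyl dienoate
Product: 20 allyl (5S,6R,7R,10S)-7-hydroxy ester adduct (ring B closed; C-5 isopropenyl cis to C-10 methyl), via hydroxy-o-quinodimethane 19 (not isolated)
Conditions: Ti(Oi-Pr)4, (R,R)-TADDOL (complex preformed, i-PrOH removed), 18 (3 equiv), PhMe, hν (366 nm), 20 °C, degassed
Reagents that add atoms: none
Why: n→π* excitation of the formyl group of 15 (its oxygen held syn to C-10–H by the flanking methoxy group) is followed by 1,5-hydrogen transfer from C-10 and gives the hydroxy-o-quinodimethane 19, in which C-9=C-10 lies inside the seven-membered lactone so that C-1 is locked outside and the methyl group inside, while the racemic C-10 centre of 15 is erased; the titanium TADDOLate binds the dienol oxygen and the ester carbonyl of 18 and delivers the α,β-double bond endo. The closest known reaction type is the titanium-TADDOLate-mediated enantioselective photoenolisation/Diels–Alder reaction of 3,6-dialkoxy-2-alkylbenzaldehydes with enoates and enones; here the benzylic diene terminus is more highly substituted. Ring B is closed by an intermolecular suprafacial [4π+2π] cycloaddition that forms C-6–C-7 and C-5–C-10 together. C-10 is set by the ring-locked diene geometry (outside C-1 ends cis to the endo ester), C-5 by the E geometry of 18 (isopropenyl exo, hence trans to the ester and cis to the C-10 methyl), C-6 and C-7 by the endo, OH-outside transition state, and the absolute sense by the TADDOL ligand. The step needs ortho regioselectivity (ester-bearing carbon to C-7), α,β- over γ,δ-site selectivity and endo selectivity, all secured by chelation of the ester to the titanium-bound dienol oxygen and by the larger HOMO coefficient at C-10, remote from that oxygen.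

**Step 10**
Reactants: 20 hydroxy ester adduct
Product: 21 allyl (5S,10S)-7-oxo-6-carboxylate (β-keto ester; C-6 epimers and enol)
Conditions: Dess–Martin periodinane, NaHCO3, CH2Cl2, 0 °C to rt
Reagents that add atoms: none
Why: Dess–Martin oxidation of the secondary benzylic alcohol; neutral conditions spare the isopropenyl group and the lactone.

**Step 11**
Reactants: 21 β-keto allyl ester
Product: 23 (5S,10S)-keto lactone (C-6 now CH2), via beta-keto acid 22 (not isolated)
Conditions: Pd(OAc)2 (cat.), PPh3, HCO2H, Et3N, THF, rt
Reagents that add atoms: none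
Why: Tsuji–Trost deallylation with formate as hydride donor, then decarboxylation of the β-keto acid; no nucleophilic amine is present to open the aryl lactone, and C-5 is not enolisable.

**Step 12**
Reactants: 23 keto lactone
Product: 25 (5S,10S)-14-hydroxy keto lactone, via aryloxydichloroborane 24 (not isolated)
Conditions: BCl3, CH2Cl2, −78 to −20 °C; then aq NaHCO3
Reagents that add atoms: none
Why: Chelation-controlled ether cleavage; boron bound to the C-7 carbonyl activates only the peri methoxy group on C-14, while the C-12 methoxy group, flanked by the acylated O-11 and isopropyl, is not chelated.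

**Step 13**
Reactants: 25 14-hydroxy keto lactone
Product: 26 3-[(1S,2S)-5,8-dihydroxy-7-methoxy-1-methyl-4-oxo-6-(propan-2-yl)-2-(prop-1-en-2-yl)-1,2,3,4-tetrahydronaphthalen-1-yl]propanoic acid (CNP0249049.1)
Conditions: LiOH, degassed THF/H2O, 0 °C to rt; then degassed 1 M HCl, Na2S2O4 wash
Reagents that add atoms: water, O
Why: Saponification of the aryl lactone (phenoxide leaving group) releases O-11–H and the C-3 acid; C-5 and C-10 cannot epimerise, and air is excluded because the product is a hydroquinone.

**Compound list**
1 | 1,3-dimethoxybenzene | COc1cccc(OC)c1 | starting material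
2 | acetone | CC(C)=O | starting material
3 | 2,6-dimethoxyphenyllithium | [Li]c1c(OC)cccc1OC | intermediate (not isolated)
4 | 2-(2,6-dimethoxyphenyl)propan-2-ol | CC(C)(O)c1c(OC)cccc1OC | intermediate
5 | 1,3-dimethoxy-2-(propan-2-yl)benzene | CC(C)c1c(OC)cccc1OC | intermediate
6 | [2,4-dimethoxy-3-(propan-2-yl)phenyl]lithium | [Li]c1ccc(OC)c(C(C)C)c1OC | intermediate (not isolated)
7 | dimethyl [2,4-dimethoxy-3-(propan-2-yl)phenyl]boronate | COB(OC)c1ccc(OC)c(C(C)C)c1OC | intermediate (not isolated)
8 | 2,4-dimethoxy-3-(propan-2-yl)phenol | Oc1ccc(OC)c(C(C)C)c1OC | intermediate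
9 | (E)-1-bromobut-2-ene (crotyl bromide) | C/C=C/CBr | starting material
10 | 1-[(2E)-but-2-en-1-yloxy]-2,4-dimethoxy-3-(propan-2-yl)benzene | C/C=C/COc1ccc(OC)c(C(C)C)c1OC | intermediate
11 | 6-(but-3-en-2-yl)-2,4-dimethoxy-3-(propan-2-yl)cyclohexa-2,4-dien-1-one (stereoisomer mixture) | O=C1C(OC)=C(C(C)C)C(OC)=CC1C(C)C=C | intermediate (not isolated)
12 | rac-6-(but-3-en-2-yl)-2,4-dimethoxy-3-(propan-2-yl)phenol | C=CC(C)c1cc(OC)c(C(C)C)c(OC)c1O | intermediate
13 | rac-7,9-dimethoxy-5-methyl-8-(propan-2-yl)-4,5-dihydro-1-benzoxepin-2(3H)-one | CC1CCC(=O)Oc2c(OC)c(C(C)C)c(OC)cc12 | intermediate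
14 | rac-6-[chloro(methoxy)methyl] derivative of 13 | COC(Cl)c1c(OC)c(C(C)C)c(OC)c2OC(=O)CCC(C)c12 | intermediate (not isolated)
15 | rac-7,9-dimethoxy-5-methyl-2-oxo-8-(propan-2-yl)-2,3,4,5-tetrahydro-1-benzoxepine-6-carbaldehyde | O=Cc1c(OC)c(C(C)C)c(OC)c2OC(=O)CCC(C)c12 | intermediate
16 | methacrolein (2-methylprop-2-enal) | CC(=C)C=O | starting material
17 | prop-2-en-1-yl (diethoxyphosphoryl)acetate | CCOP(=O)(OCC)CC(=O)OCC=C | starting material
18 | prop-2-en-1-yl (2E)-4-methylpenta-2,4-dienoate | C=C(C)/C=C/C(=O)OCC=C | intermediate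
19 | hydroxy-o-quinodimethane from 15 (OH outside; C-9=C-10 inside the lactone ring, methyl inside) | O/C=C1\C(OC)=C(C(C)C)C(OC)=C2OC(=O)CCC(C)=C12 | intermediate (not isolated)
20 | allyl (5S,6R,7R,10S)-7-hydroxy-14,12-dimethoxy adduct: ring B with C-7 OH, C-6 CO2allyl, C-5 isopropenyl, C-10 methyl; C-1–C-3 lactone to O-11 | C=C(C)[C@@H]1[C@@H](C(=O)OCC=C)[C@@H](O)c2c(OC)c(C(C)C)c(OC)c3OC(=O)CC[C@]1(C)c23 | intermediate
21 | (5S,10S)-7-oxo-6-(allyloxycarbonyl) lactone (β-keto ester) | C=C(C)[C@@H]1C(C(=O)OCC=C)C(=O)c2c(OC)c(C(C)C)c(OC)c3OC(=O)CC[C@]1(C)c23 | intermediate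
22 | (5S,10S)-7-oxo-6-carboxylic acid lactone (β-keto acid) | C=C(C)[C@@H]1C(C(=O)O)C(=O)c2c(OC)c(C(C)C)c(OC)c3OC(=O)CC[C@]1(C)c23 | intermediate (not isolated)
23 | (5S,10S)-12,14-dimethoxy-7-oxo lactone (keto lactone) | C=C(C)[C@@H]1CC(=O)c2c(OC)c(C(C)C)c(OC)c3OC(=O)CC[C@]1(C)c23 | intermediate
24 | (5S,10S)-14-(dichloroboryloxy)-12-methoxy-7-oxo lactone | C=C(C)[C@@H]1CC(=O)c2c(OB(Cl)Cl)c(C(C)C)c(OC)c3OC(=O)CC[C@]1(C)c23 | intermediate (not isolated)
25 | (5S,10S)-14-hydroxy-12-methoxy-7-oxo lactone | C=C(C)[C@@H]1CC(=O)c2c(O)c(C(C)C)c(OC)c3OC(=O)CC[C@]1(C)c23 | intermediate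
26 | 3-[(1S,2S)-5,8-dihydroxy-7-methoxy-1-methyl-4-oxo-6-(propan-2-yl)-2-(prop-1-en-2-yl)-1,2,3,4-tetrahydronaphthalen-1-yl]propanoic acid | C=C(C)[C@@H]1CC(=O)c2c(O)c(C(C)C)c(OC)c(O)c2[C@@]1(C)CCC(=O)O | target

**Step count and risks**
Total: 13 steps. Longest linear sequence: 12 steps (steps 1–7 and 9–13); step 8 prepares the dienophile.

Step 9 (most likely to fail). Bimolecular capture of the hindered, transient dienol may lose to re-ketonisation and to a [1,5]-hydrogen shift from the inside methyl group. Triplet energy transfer may scramble the geometry of the dienoate. The titanium alkoxide may open the aryl lactone before cycloaddition and so unlock the diene geometry. Facial discrimination by the ligand may also be weak. The fallback separates light from the cycloaddition; it sets out from 15 and comes back at 20. Aldehyde 15 would be irradiated alone (366 nm, degassed benzene) so that the dienol closes by conrotatory 4π-electrocyclisation to the benzocyclobutenol F1. F1 would then be converted in the dark into its titanium TADDOLate alkoxide and warmed in toluene (40–60 °C) with 18. Alkoxide-accelerated ring opening, with oxygen and the ring-bound C-1 rotating outward, should regenerate the same titanium dienolate without excited states present, and its capture by 18 should give 20.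

Step 12. Hydrogen chloride addition to, or cationic cyclisation of, the isopropenyl group under the Lewis acid, and competing loss of the second methyl ether. The fallback removes the O-14 methyl group oxidatively; it sets out from 23 and comes back at 26. Saponification of 23 (LiOH, degassed THF/H2O) would give the 11-hydroxy-14-methoxy acid F2. Its para-methoxyphenol unit would be oxidised with PhI(OAc)2 in MeCN/H2O at 0 °C to the 11,14-quinone acid F3, with loss of methanol. Reduction with Na2S2O4 (EtOAc/H2O) should give 26, so the hydroquinone is formed only at the end and under reducing conditions.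

Step 6. Formation of the branched acyl-palladium species or alkene isomerisation, which would lead to six- or five-membered lactones. The fallback builds the ring by metathesis; it sets out from 12 and comes back at 13. Phenol 12 would be acylated with acryloyl chloride (Et3N, CH2Cl2) to the aryl acrylate F4. Ring-closing metathesis with a second-generation ruthenium benzylidene catalyst would give the unsaturated benzoxepinone F5. Hydrogenation (H2, Pd/C, EtOAc) of the conjugated ring alkene should then give 13.

**Further compounds**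
F1 | step 9 | rac-benzocyclobutenol from 15 (cyclobutene across C-7, C-8, C-9, C-10; OH cis to the C-10 methyl; lactone retained) | O[C@@H]1c2c(OC)c(C(C)C)c(OC)c3OC(=O)CC[C@]1(C)c23
F2 | step 12 | 3-[(1S,2S)-8-hydroxy-5,7-dimethoxy-1-methyl-4-oxo-6-(propan-2-yl)-2-(prop-1-en-2-yl)-1,2,3,4-tetrahydronaphthalen-1-yl]propanoic acid | C=C(C)[C@@H]1CC(=O)c2c(OC)c(C(C)C)c(OC)c(O)c2[C@@]1(C)CCC(=O)O
F3 | step 12 | (5S,10S)-12-methoxy-7-oxo-11,14-quinone acid (3-[(1S,2S)-7-methoxy-1-methyl-4,5,8-trioxo-6-(propan-2-yl)-2-(prop-1-en-2-yl)-1,2,3,4,5,8-hexahydronaphthalen-1-yl]propanoic acid) | C=C(C)[C@@H]1CC(=O)C2=C(C(=O)C(OC)=C(C(C)C)C2=O)[C@@]1(C)CCC(=O)O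
F4 | step 6 | rac-6-(but-3-en-2-yl)-2,4-dimethoxy-3-(propan-2-yl)phenyl prop-2-enoate | C=CC(=O)Oc1c(C(C)C=C)cc(OC)c(C(C)C)c1OC
F5 | step 6 | rac-7,9-dimethoxy-5-methyl-8-(propan-2-yl)-1-benzoxepin-2(5H)-one | CC1C=CC(=O)Oc2c(OC)c(C(C)C)c(OC)cc12
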